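## Analysis of the target

With the ring carbons numbered C1–C11 along the SMILES string (C1 senecioate carbinol, C2 methylene, C3 isovalerate carbinol, C4 CMe2, C5 and C6 methines, C7 ketone, C8=C9 alkene with the methyl on C9, C10 methine, C11 quaternary methyl-bearing carbon), the skeleton is a longipinane-type tricyclo[5.4.0.0(2,8)]undecane. Its core is the cyclobutane C5–C6–C11–C10: C6 and C10 are spanned by the enone bridge C7(=O)–C8=C9 (a verbenone-like bicyclo[3.1.1]heptenone), and C5 and C11 by the four-carbon bridge C4–C3–C2–C1, which closes a seven-membered ring. Of the six stereocentres (C1, C3, C5, C6, C10, C11) the four on the cyclobutane are interlocked, because the two bridges must lie on opposite faces of the four-membered ring; C4 and C1 therefore point away from the enone bridge, the C11 methyl lies over it, and C10 and C11 follow once C5 and C6 are set. In the ring C1–C2–C3–C4–C5–C6–C11 the C1 oxygen sits on the face of the C5 and C6 hydrogens and the C3 oxygen on the opposite face, and the two oxygens carry different acyl groups, so they have to be introduced separately and without migration. Sensitive groups are the strained cyclobutyl enone (light, strong acid), the senecioate (deconjugation by base, conjugate reduction) and the two ester linkages. The difficulty is the four-membered ring, in which quaternary C11 sits between oxygenated C1 and the ring-fusion carbons, with a second quaternary carbon, C4, next door on C5. The strategy rests on one feature: C11 carries the oxygenated C1 and hangs on C6, which is 1,3 to C10 in the six-membered ring, so a C11–C1 epoxide is a masked tertiary radical that reaches C10 across C6–C5, provided that C10 is the β-carbon of a carvone-type enone C8(=O)–C9(CH3)=C10. The price is that the ketone then emerges at C8 and has to be moved to C7.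

## Retrosynthetic reasoning

**C7 carbonyl (29 ⇒ 28 ⇒ 27 ⇒ 26).** The enone of 29 cannot come straight from the ring closure, because the radical acceptor needs its carbonyl at C8. The C7 oxygen is therefore removed first: 28 has C7 as the only ring methylene allylic to C8=C9 (C10 is a bridgehead), so a pinene-to-verbenone type C–H oxidation is the forward step. The alkene of 28 comes from the more substituted enol triflate 27 of ketone 26, which also erases the C9 centre.

**C1 ester (26 ⇒ 24 + 25).** Cutting the senecioate leaves alcohol 24, in which C1–OH is the only free hydroxyl. The two esters are thus told apart by the order of events, not by protecting groups.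

**C10–C11 (24 ⇒ 21).** This is the key disconnection. Cutting the cyclobutane here gives a tertiary C11 radical and an enone. The radical is masked as the C11–C1 epoxide of 21, so the same oxygen that triggers the closure becomes the C1 carbinol with its configuration intact. Any other cyclobutane bond would leave C1 to be oxygenated later beside a quaternary centre.

**C11–C1 oxygen and alkene (21 ⇒ 20 ⇒ 19).** The epoxide comes from the trisubstituted cycloheptene 20 by attack on its convex face. The alkene is cut by ring-closing metathesis, which leaves an isopropenyl group on C6 (a carvone feature) and an allyl group on C3 in 19. The two chains must be cis on the six-membered ring, which is also what the key step requires.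

**C3 ester and C2–C3 (19 ⇒ 17 + 18; 17 ⇒ 14 + 15).** The isovalerate is put on as soon as the C3 hydroxyl exists. C3 is remote from the ring stereocentres and attached to quaternary C4, so it is set by the chiral allylborane 15 on the non-enolisable aldehyde 14, not by substrate control.

**C4–C5 (14 ⇒ 13 ⇒ 12 ⇒ 9).** The bond between quaternary C4 and ring carbon C5 must be cis to the C6 substituent. C5 is not an electrophilic position of 1, and conjugate-addition/aldol annulations would leave C6 unsubstituted or give the trans isomer. A [3,3] shift of the isobutyrate 9 solves both problems: the ester oxygen on C9 hands the carbon over to C5 on its own face, and the ring alkene returns to C9=C10. Acid 12 is then adjusted to aldehyde 14 through diol 13, which at the same time restores the C8 ketone.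

**Transposition on the six-membered ring (9 ⇒ 7 + 8; 7 ⇒ 4 ⇒ 3 ⇒ 2 ⇒ 1).** The tertiary allylic alcohol 7 (C9–OH cis to the isopropenyl group, alkene C10=C5) is the allylic transposition product of epoxide 4, which comes from 1 by 1,2-reduction, hydroxyl-directed epoxidation and esterification. Compound 1 supplies C5–C10, the C9 methyl, the isopropenyl group (C11 and its methyl) and the C6 configuration; 8 supplies C3, C4 and the gem-dimethyl group.

## Alternatives that were turned down

**Alternative 1: Wolff ring contraction of a bridged cyclopentanone.**
- Disconnection: the C5–C10 bond of the cyclobutane.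
- Forward key step: irradiation (or PhCO2Ag) in methanol of the bridged α-diazo ketone A1 (diazo group on C10, carbonyl C9). C5 migrates from C9 to C10 with retention and the ketene is trapped, giving the bicyclo[4.1.1]octenone methyl ester A2 (ester C9 on C10, silyloxymethyl C7 on C6).
- For: ring contraction with loss of nitrogen is irreversible and little affected by crowding. On the certainty of the ring-forming event it is stronger than a 4-exo radical closure.
- Against: A2 has neither the six-membered enone ring nor the two oxygens.
  - C7 and C9 must still be joined through a new C8, and C9 needs its methyl.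
  - The ester-bearing C10 is epimerisable and must be cis to C7 for any closure.
  - The C1 ketone and C2=C3 alkene must be turned into the trans C1/C3 diester, with oxygen delivered to C3 beside quaternary C4.
  - Diazo transfer to C10 next to quaternary C11 needs prior activation, and A1 is itself a bridged bicycle of comparable difficulty.
- Comparison: the chosen strategy accepts a less certain closure, but that closure is the last skeletal bond. The C3 ester is in place, the C1 oxygen is revealed by the same step, and four steps remain.

**Alternative 2: rhodium hydroacylation closes the bridged six-membered ketone.**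
- Disconnection: C7–C8.
- Forward key step: [Rh(Ph2PCH2CH2PPh2)]ClO4 (monovalent rhodium) inserts into the formyl C–H of the cyclobutane aldehyde A3. The isopropenyl group on C10 inserts with rhodium on the terminal carbon C8, and reductive elimination gives the tricyclic diketone A4.
- For: the ketone is made directly at C7, so no carbonyl transposition is needed. The chosen route spends three steps on this, and the alternative is clearly stronger here. It is also atom-economical and neutral.
- Against: hydroacylation is dependable for five-membered ketones. Here a six-membered ring must form from a hindered acyl rhodium hydride and a 1,1-disubstituted alkene, where decarbonylation is the expected competitor. More fundamentally, the cyclobutane with all four stereocentres, including the 1,3-cis formyl and isopropenyl groups, must already exist in A3, so the hardest ring is moved into the precursor. The C1/C3 oxygens are again left for late in the synthesis.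
- Comparison: the chosen strategy builds the cyclobutane itself, from a chiral-pool six-membered ring.

**Alternative 3: cross-conjugated enolate displaces a tosylate to close the cyclobutane.**
- Disconnection: C6–C11.
- Forward key step: KOC(CH3)3 deprotonates C11 of the cis-fused cycloheptenone tosylate A5 (C4 is quaternary, so only the cross-conjugated enolate can form). The enolate displaces the C6 tosylate with inversion to give the tricyclic dienone A6.
- For: the closure is ionic and stereospecific and creates quaternary C11. A6 already has the C8=C9 alkene, so only the allylic oxidation remains for the enone. On steps after the key step for that ring it is shorter than the chosen route.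
- Against: a fully substituted enolate carbon must attack a secondary tosylate flanked by the ring fusion in a 4-exo-tet mode, where E2 elimination and O-alkylation are the expected competitors. The tosylate must be set anti to the approaching C11 on the concave face. A6 still needs the C1 ketone and C2=C3 alkene converted into the trans diester, two stereoselective events on the strained tricycle with oxygen entering beside quaternary C4.
- Comparison: the chosen route sets C3 under reagent control before any strain is present, and C1 comes from the epoxide that drives the closure.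

Key step: step 13

**Remarks.**
- Locants C1–C11 are those of the target. In the six-membered ring, β is the face carrying the C6 isopropenyl group (later C11) and α the other face.
- For the seven-membered ring C1–C2–C3–C4–C5–C6–C11, "convex" is the face of the C5 and C6 hydrogens and "concave" the face on which the six-membered ring is attached.
- In SMILES strings of titanium species the cyclopentadienyl rings are drawn σ-bonded.
- Assumption: 15 is used as the commercial solution of the enantiomer derived from (−)-α-pinene, which adds allyl to the Re face of an aldehyde.

## Route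

**Step 1**
Reactants: 1 (S)-(+)-carvone
Product: 2 (1S,5S)-cis-carveol (C8 hydroxyl β)
Conditions: NaBH4, CeCl3·7H2O, MeOH, −20 to 0 °C
Reagents that add atoms: none
Why: Luche reduction: 1,2-hydride addition to the enone, with axial attack on the half-chair carrying an equatorial isopropenyl group, should give the cis alcohol; the minor trans epimer is removed by chromatography.

**Step 2**
Reactants: 2 (1S,5S)-cis-carveol
Product: 3 epoxy alcohol (C8 hydroxyl/C9–C10 epoxide oxygen/C6 isopropenyl all β)
Conditions: VO(acac)2 (cat.), t-BuOOH, CH2Cl2, 0 °C to rt
Reagents that add atoms: tert-butyl hydroperoxide, CC(C)(C)OO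
Why: Hydroxyl-directed epoxidation: the vanadium-bound peroxide is delivered to the allylic ring alkene on the face of the hydroxyl, and the isolated isopropenyl alkene should not react.

**Step 3**
Reactants: 3 epoxy alcohol
Product: 4 epoxy pivalate (C8 pivaloyloxy β; epoxide β)
Conditions: pivaloyl chloride, pyridine, DMAP (cat.), CH2Cl2, 0 °C to rt
Reagents that add atoms: pivaloyl chloride, CC(C)(C)C(Cl)=O
Why: Esterification without an alkoxide, so no Payne rearrangement; the pivalate has no α-hydrogen (inert to the amide base of step 6) and is removed by the hydride of step 7.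

**Step 4**
Reactants: 4 epoxy pivalate
Product: 7 tertiary allylic alcohol (C8 pivaloyloxy/C9 hydroxyl/C6 isopropenyl all β; C9 methyl α; C10=C5 alkene), via hydroxy selenide 5 (not isolated), via selenoxide 6 (not isolated)
Conditions: (PhSe)2, NaBH4, EtOH, 0 °C to reflux; then THF, 30% H2O2, pyridine, 0 °C to rt
Reagents that add atoms: diphenyl diselenide, c1ccc(cc1)[Se][Se]c1ccccc1 and hydrogen peroxide, OO (selenium and its oxygen are carried only by 5 and 6)
Why: Epoxide-to-allylic-alcohol transposition: benzeneselenolate opens the epoxide at secondary C10 with inversion (trans-diaxial opening with the isopropenyl and pivaloyloxy groups equatorial), leaving the tertiary C9 hydroxyl on the β face. Oxidation to selenoxide 6 and syn elimination can only take a hydrogen from C5, because C9 is fully substituted, which places the alkene at C10=C5.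

**Step 5**
Reactants: 7 tertiary allylic alcohol; 8 2-methylpropanoyl chloride
Product: 9 C9 2-methylpropanoate of 7
Conditions: 8 (excess), DMAP, Et3N, CH2Cl2, reflux
Reagents that add atoms: 8 2-methylpropanoyl chloride, CC(C)C(Cl)=O
Why: Acylpyridinium (and ketene) acylation of the hindered tertiary alcohol; no alkoxide is generated, so the neighbouring pivalate stays where it is.

**Step 6**
Reactants: 9 C9 2-methylpropanoate
Product: 12 acid (2-methyl-2-[3-methyl-4-(pivaloyloxy)-6-(prop-1-en-2-yl)cyclohex-2-en-1-yl]propanoic acid; substituents on C5/C6/C8 all β; C9=C10 alkene), via silyl ketene acetal 10 (not isolated), via trimethylsilyl ester 11 (not isolated)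
Conditions: LiN(iPr)2, Me3SiCl, Et3N, THF, −78 to 60 °C; then 1 M HCl
Reagents that add atoms: chlorotrimethylsilane, C[Si](C)(C)Cl (silicon is carried only by 10 and 11)
Why: Ireland–Claisen rearrangement: the ketene acetal 10 rearranges suprafacially across C9–C10=C5, so C4 is delivered to C5 on the β face from which the C9 oxygen departs, cis to the isopropenyl group on C6. The migrating terminus carries two methyls, so enolate geometry is irrelevant, and the tertiary allylic ester gains the trisubstituted C9=C10 alkene.

**Step 7**
Reactants: 12 acid
Product: 13 diol (4-(1-hydroxy-2-methylpropan-2-yl)-2-methyl-5-(prop-1-en-2-yl)cyclohex-2-en-1-ol; substituents on C5/C6/C8 all β)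
Conditions: LiAlH4, THF, 0 °C to reflux
Reagents that add atoms: none
Why: Hydride reduction of the acid to the neopentyl alcohol; the same reagent cleaves the pivalate, so no separate deprotection is needed.

**Step 8**
Reactants: 13 diol
Product: 14 keto aldehyde (2-methyl-2-[3-methyl-4-oxo-6-(prop-1-en-2-yl)cyclohex-2-en-1-yl]propanal; C5 and C6 substituents cis)
Conditions: Dess–Martin periodinane, NaHCO3, CH2Cl2, rt
Reagents that add atoms: none
Why: Dess–Martin oxidation of both hydroxyls: the allylic C8 alcohol gives back the carvone-type enone and the neopentyl alcohol gives a non-enolisable aldehyde.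

**Step 9**
Reactants: 14 keto aldehyde; 15 (+)-B-allyldiisopinocampheylborane
Product: 17 homoallylic alcohol (4-[(3R)-3-hydroxy-2-methylhex-5-en-2-yl]-2-methyl-5-(prop-1-en-2-yl)cyclohex-2-en-1-one; C5 and C6 substituents cis), via borinate 16 (not isolated)
Conditions: 15, Et2O, −78 °C; then 2-aminoethanol, rt
Reagents that add atoms: 15 (+)-B-allyldiisopinocampheylborane, C=CCB([C@H]1C[C@H]2C[C@@H]([C@@H]1C)C2(C)C)[C@H]1C[C@H]2C[C@@H]([C@@H]1C)C2(C)C
Why: Brown allylation: chair-like (Zimmerman–Traxler) transfer of the allyl group to the Re face of the aldehyde sets C3 as R under reagent control. The aldehyde reacts far faster than the hindered conjugated ketone at −78 °C, and the amino alcohol work-up avoids alkaline peroxide, which would epoxidise the enone.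

**Step 10**
Reactants: 17 homoallylic alcohol; 18 3-methylbutanoyl chloride
Product: 19 C3 3-methylbutanoate of 17
Conditions: 18, pyridine, DMAP, CH2Cl2, 0 °C to rt
Reagents that add atoms: 18 3-methylbutanoyl chloride, CC(C)CC(Cl)=O
Why: DMAP-catalysed acylation of the hindered secondary alcohol; the isovalerate is installed before the C1 oxygen exists, so the two esters never have to be told apart.

**Step 11**
Reactants: 19 C3 3-methylbutanoate
Product: 20 cis-fused bicyclic dienone (bicyclo[5.4.0]undecane skeleton; C8 ketone; C9=C10 and C11=C1 alkenes; C3 ester on the concave face)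
Conditions: second-generation Grubbs catalyst RuCl2(=CHPh)(PCy3)(H2IMes) (5 mol%), toluene, 80 °C
Reagents that add atoms: none
Why: Ring-closing metathesis of the monosubstituted alkene with the 1,1-disubstituted isopropenyl group gives the trisubstituted cycloheptene. The cis arrangement of the two chains on C5 and C6 allows closure, and the conjugated trisubstituted C9=C10 alkene should be inert to the ruthenium carbene.

**Step 12**
Reactants: 20 cis-fused bicyclic dienone
Product: 21 epoxy enone (C11–C1 epoxide with the oxygen on the convex face; C3 3-methylbutanoate in place)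
Conditions: mCPBA, NaHCO3, CH2Cl2, 0 °C
Reagents that add atoms: 3-chloroperbenzoic acid, OOC(=O)c1cccc(Cl)c1
Why: Prilezhaev epoxidation of the electron-rich trisubstituted alkene; the enone alkene is electron-poor and should not react. The concave face of C11=C1 is screened by the six-membered ring at allylic C6 and by the C3 ester, so oxygen should arrive on the convex face, syn to the ring-fusion hydrogens, which sets C1.

**Step 13**
Reactants: 21 epoxy enone
Product: 24 tricyclic alcohol (C1 hydroxyl; C3 3-methylbutanoate; C8 ketone; C9 methyl on the side of C11), via C11 radical 22 (not isolated), via titanium enolate 23 (not isolated)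
Conditions: (C5H5)2TiCl2 (2.5 equiv), Zn dust, THF, rt, which gives (C5H5)2TiCl in the flask; slow addition of 21; then cold 1 M HCl
Reagents that add atoms: (C5H5)2TiCl, Cl[Ti](C1C=CC=C1)C1C=CC=C1 (titanium is carried only by 22 and 23)
Why: (C5H5)2TiCl (trivalent titanium), generated in the flask by zinc reduction of (C5H5)2TiCl2, transfers one electron to the epoxide and the C11–O bond breaks to the tertiary radical 22, while the oxygen stays on C1 as a titanium alkoxide with its configuration. The radical adds to C10, the β-carbon of the enone, and a second equivalent reduces the α-keto radical at C9 to the titanium enolate 23, which drains the otherwise reversible closure; protonation on work-up gives 24. The closest known reaction type is titanocene-mediated reductive epoxide opening followed by radical addition to enones, including 4-exo closures of epoxycarvone-type substrates to pinane skeletons. Only the C10–C11 bond is formed: along the tether C11–C6–C5–C10 it is a 4-exo-trig closure, and it completes the bicyclo[3.1.1]heptanone and the second seven-membered ring at the same time. C11 is fixed by the C1–C4 tether (C1 stays on the side of C4, the methyl ends over the six-membered ring), C10 by C6 (a one-carbon bridge can only span C6 and C10 on the face carrying C11), and C9 by protonation on the face away from the C11 methyl, a centre erased in step 15. The step needs homolysis towards tertiary C11 rather than C1, closure faster than hydrogen loss or reduction of the radical, and no reduction of the enone; the cis ring fusion puts C11 axial on the half-chair while the bulky C4 stays equatorial, so the radical orbital sits over C10, and a nucleophilic tertiary radical is polarity-matched with the enone.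

**Step 14**
Reactants: 24 tricyclic alcohol; 25 3-methylbut-2-enoyl chloride
Product: 26 C1 3-methylbut-2-enoate of 24 (C8 ketone)
Conditions: 25, pyridine, DMAP, CH2Cl2, 0 °C
Reagents that add atoms: 25 3-methylbut-2-enoyl chloride, CC(C)=CC(Cl)=O
Why: Acylation of the only free hydroxyl through the acylpyridinium; pyridine is used in place of a trialkylamine so that 25 is not dehydrochlorinated to the vinylketene, which would give the deconjugated ester.

**Step 15**
Reactants: 26 C1 3-methylbut-2-enoate
Product: 27 C8–C9 enol triflate
Conditions: (CF3SO2)2O, 2,6-di-tert-butyl-4-methylpyridine, CH2Cl2, 0 °C to rt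
Reagents that add atoms: trifluoromethanesulfonic anhydride, O=S(=O)(OS(=O)(=O)C(F)(F)F)C(F)(F)F
Why: Enol triflate formation under weakly basic conditions should favour the more substituted C8=C9 enol (the alkene position of a pinene); both esters tolerate it, and the C9 centre from step 13 disappears.

**Step 16**
Reactants: 27 C8–C9 enol triflate
Product: 28 C8=C9 alkene (C7 methylene)
Conditions: Pd(OAc)2 (cat.), PPh3, HCO2H, Bu3N, DMF, 60 °C
Reagents that add atoms: none
Why: Palladium-catalysed formate reduction of the vinyl triflate (oxidative addition, formate exchange, decarboxylation to the palladium hydride, reductive elimination). Formate is preferred over a tin hydride, which with zerovalent palladium can also reduce the conjugated senecioate.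

**Step 17**
Reactants: 28 C8=C9 alkene
Product: 29 target CNP0335239.1
Conditions: CrO3, 3,5-dimethylpyrazole, CH2Cl2, −20 °C, dark
Reagents that add atoms: chromium trioxide, O=[Cr](=O)=O
Why: Allylic oxidation with the CrO3–3,5-dimethylpyrazole complex: C7 is the only ring methylene allylic to C8=C9 (C10 is a bridgehead), so the enone should form as in the pinene-to-verbenone oxidation; the methyls of the electron-poor senecioate are far less reactive.

## Compound list

1 | (S)-(+)-carvone, (5S)-2-methyl-5-(prop-1-en-2-yl)cyclohex-2-en-1-one | O=C1C(C)=CC[C@H](C(C)=C)C1 | starting material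
2 | (1S,5S)-cis-carveol, (1S,5S)-2-methyl-5-(prop-1-en-2-yl)cyclohex-2-en-1-ol | O[C@@H]1C(C)=CC[C@H](C(C)=C)C1 | intermediate
3 | epoxy alcohol, 1-methyl-4-(prop-1-en-2-yl)-7-oxabicyclo[4.1.0]heptan-2-ol with hydroxyl, epoxide oxygen and isopropenyl all β | O[C@@H]1[C@]2(C)O[C@@H]2C[C@H](C(C)=C)C1 | intermediate
4 | epoxy pivalate (2,2-dimethylpropanoate of 3) | CC(C)(C)C(=O)O[C@@H]1[C@]2(C)O[C@@H]2C[C@H](C(C)=C)C1 | intermediate
5 | hydroxy selenide (C8 pivaloyloxy β, C9 hydroxyl β, C10 phenylselanyl α) | CC(C)(C)C(=O)O[C@@H]1[C@](C)(O)[C@@H]([Se]c2ccccc2)C[C@H](C(C)=C)C1 | intermediate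
6 | selenoxide of 5 | CC(C)(C)C(=O)O[C@@H]1[C@](C)(O)[C@@H]([Se](=O)c2ccccc2)C[C@H](C(C)=C)C1 | intermediate
7 | tertiary allylic alcohol, 2-hydroxy-2-methyl-5-(prop-1-en-2-yl)cyclohex-3-en-1-yl 2,2-dimethylpropanoate, pivaloyloxy, hydroxyl and isopropenyl all β | CC(C)(C)C(=O)O[C@@H]1[C@](C)(O)C=C[C@H](C(C)=C)C1 | intermediate
8 | 2-methylpropanoyl chloride | CC(C)C(Cl)=O | starting material
9 | C9 2-methylpropanoate of 7 | CC(C)(C)C(=O)O[C@@H]1[C@](C)(OC(=O)C(C)C)C=C[C@H](C(C)=C)C1 | intermediate
10 | trimethylsilyl ketene acetal of 9 | CC(C)(C)C(=O)O[C@@H]1[C@](C)(OC(O[Si](C)(C)C)=C(C)C)C=C[C@H](C(C)=C)C1 | intermediate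
11 | trimethylsilyl ester of 12 | CC(C)(C)C(=O)O[C@@H]1C(C)=C[C@H](C(C)(C)C(=O)O[Si](C)(C)C)[C@H](C(C)=C)C1 | intermediate
12 | 2-methyl-2-[3-methyl-4-(pivaloyloxy)-6-(prop-1-en-2-yl)cyclohex-2-en-1-yl]propanoic acid, substituents on C5, C6 and C8 all β | CC(C)(C)C(=O)O[C@@H]1C(C)=C[C@H](C(C)(C)C(O)=O)[C@H](C(C)=C)C1 | intermediate
13 | 4-(1-hydroxy-2-methylpropan-2-yl)-2-methyl-5-(prop-1-en-2-yl)cyclohex-2-en-1-ol, substituents on C5, C6 and C8 all β | O[C@@H]1C(C)=C[C@H](C(C)(C)CO)[C@H](C(C)=C)C1 | intermediate
14 | 2-methyl-2-[3-methyl-4-oxo-6-(prop-1-en-2-yl)cyclohex-2-en-1-yl]propanal, C5 and C6 substituents cis | O=C1C(C)=C[C@H](C(C)(C)C=O)[C@H](C(C)=C)C1 | intermediate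
15 | (+)-B-allyldiisopinocampheylborane (isopinocampheyl groups from (−)-α-pinene) | C=CCB([C@H]1C[C@H]2C[C@@H]([C@@H]1C)C2(C)C)[C@H]1C[C@H]2C[C@@H]([C@@H]1C)C2(C)C | starting material
16 | diisopinocampheylborinate of 17 | O=C1C(C)=C[C@H](C(C)(C)[C@H](OB([C@H]2C[C@H]3C[C@@H]([C@@H]2C)C3(C)C)[C@H]2C[C@H]3C[C@@H]([C@@H]2C)C3(C)C)CC=C)[C@H](C(C)=C)C1 | intermediate
17 | 4-[(3R)-3-hydroxy-2-methylhex-5-en-2-yl]-2-methyl-5-(prop-1-en-2-yl)cyclohex-2-en-1-one, C5 and C6 substituents cis | O=C1C(C)=C[C@H](C(C)(C)[C@H](O)CC=C)[C@H](C(C)=C)C1 | intermediate
18 | 3-methylbutanoyl chloride | CC(C)CC(Cl)=O | starting material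
19 | C3 3-methylbutanoate of 17 | O=C1C(C)=C[C@H](C(C)(C)[C@H](OC(=O)CC(C)C)CC=C)[C@H](C(C)=C)C1 | intermediate
20 | cis-fused bicyclo[5.4.0]undecadienone (C8 ketone, C9=C10 and C11=C1 alkenes, C3 3-methylbutanoate on the concave face) | O=C1C(C)=C[C@H]2[C@@H](C1)C(C)=CC[C@@H](OC(=O)CC(C)C)C2(C)C | intermediate
21 | epoxy enone, C11–C1 epoxide of 20 with the oxygen on the convex face | O1[C@@H]2C[C@@H](OC(=O)CC(C)C)C(C)(C)[C@@H]3[C@@H](CC(=O)C(C)=C3)[C@]12C | intermediate
22 | C11 radical with C1–O–TiCl(C5H5)2 | Cl[Ti](C1C=CC=C1)(C1C=CC=C1)O[C@@H]1C[C@@H](OC(=O)CC(C)C)C(C)(C)[C@H]2C=C(C)C(=O)C[C@H]2[C]1C | intermediate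
23 | tricyclic C8–C9 titanium enolate with C1 titanium alkoxide | Cl[Ti](C1C=CC=C1)(C1C=CC=C1)O[C@@H]1C[C@@H](OC(=O)CC(C)C)C(C)(C)[C@@H]2[C@H]3CC(O[Ti](Cl)(C4C=CC=C4)C4C=CC=C4)=C(C)[C@@H]2[C@]31C | intermediate
24 | tricyclic alcohol (C1 hydroxyl, C3 3-methylbutanoate, C8 ketone) | O[C@@H]1C[C@@H](OC(=O)CC(C)C)C(C)(C)[C@@H]2[C@H]3CC(=O)[C@H](C)[C@@H]2[C@]31C | intermediate
25 | 3-methylbut-2-enoyl chloride | CC(C)=CC(Cl)=O | starting material
26 | C1 3-methylbut-2-enoate of 24 | CC(C)=CC(=O)O[C@@H]1C[C@@H](OC(=O)CC(C)C)C(C)(C)[C@@H]2[C@H]3CC(=O)[C@H](C)[C@@H]2[C@]31C | intermediate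
27 | C8–C9 enol triflate of 26 | CC(C)=CC(=O)O[C@@H]1C[C@@H](OC(=O)CC(C)C)C(C)(C)[C@@H]2[C@H]3CC(OS(=O)(=O)C(F)(F)F)=C(C)[C@@H]2[C@]31C | intermediate
28 | C8=C9 alkene with C7 methylene | CC(C)=CC(=O)O[C@@H]1C[C@@H](OC(=O)CC(C)C)C(C)(C)[C@@H]2[C@H]3CC=C(C)[C@@H]2[C@]31C | intermediate
29 | CNP0335239.1 | CC(C)=CC(=O)O[C@@H]1C[C@@H](OC(=O)CC(C)C)C(C)(C)[C@@H]2[C@H]3C(=O)C=C(C)[C@@H]2[C@]31C | target

## Step count and least certain steps

Total step count: 17. Longest linear sequence: 17 steps (1 to 29); 8, 15, 18 and 25 are bought and enter directly.

**Step 13 (key step).** The most likely failure is interception of the tertiary radical before it closes. A second titanium centre can trap it and β-hydride elimination then gives an allylic alcohol, or hydrogen abstraction gives simple reduction. Both are plausible because a 4-exo closure is slow and reversible. One-electron reduction of the enone is a second drain. Fallback: set out from 21 and open the epoxide with MgBr2·OEt2 in Et2O at −20 °C at the tertiary carbon to give the tertiary bromohydrin F1 (bromine on C11, hydroxyl on C1 unchanged). Then generate the same radical by bromine abstraction with (Me3Si)3SiH and AIBN in toluene at 80 °C under slow addition. No metal is present to trap the radical, and the α-keto radical is quenched by hydrogen transfer from the silane. The sequence comes back to the route at 24.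

**Step 12.** Oxygen may be delivered to the concave face if the flexible cycloheptene folds so that the C4 methyls, not the six-membered ring, shield the alkene; that would invert C1. Fallback: set out from 20 and treat it with N-bromosuccinimide in aqueous THF. The bromonium ion forms on whichever face electrophiles prefer, and water opens it at tertiary C11 from the other side, giving the bromohydrin F2. NaH in THF at 0 °C then closes the epoxide by displacement at C1, so the oxygen ends on the face opposite to the one the electrophile chose. This two-step inversion of facial outcome comes back to the route at 21.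

**Step 15.** Enolisation may go towards C7 instead of C9 (loss of regiocontrol), because the C9 hydrogen is flanked by a bridgehead and a methyl. The later C–H oxidation of step 17 carries its own site-selectivity risk. Fallback, replacing steps 15–17 and built on the enolisation that is kinetically preferred: set out from 26 and deprotonate the C7 methylene with KN(SiMe3)2 in THF at −78 °C, then oxidise the enolate with 3-phenyl-2-(phenylsulfonyl)oxaziridine to give the α-hydroxy ketone F3 (the C7 configuration is of no consequence). Dess–Martin periodinane oxidises F3 to the C7,C8-dione, which can enolise only towards C9 because C6 is a bridgehead, and is therefore carried on as the diosphenol F4 (C7 ketone, C8 hydroxyl, C8=C9 alkene). PhN(SO2CF3)2 and Et3N convert F4 into the triflate F5, and the palladium–formate reduction of step 16 (Pd(OAc)2, PPh3, HCO2H, Bu3N) removes the triflate. This places the enone without any allylic C–H oxidation, and the sequence comes back to the route at 29.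

**Step 6 (with step 5).** The tertiary allylic ester may ionise or eliminate to a diene on warming, and acylation of the crowded tertiary alcohol in step 5 may be incomplete. Fallback: set out from 7 and heat it with 1,1,1-triethoxy-2-methylpropane and catalytic propanoic acid (Johnson orthoester Claisen). This uses the same suprafacial shift without a discrete ester or amide base and gives the ethyl ester F6. LiAlH4 reduces both ester groups of F6, and the sequence comes back to the route at 13.

## Further compounds

F1 | step 13 | bromohydrin from 21 with bromine on C11 and hydroxyl on C1 | O[C@@H]1C[C@@H](OC(=O)CC(C)C)C(C)(C)[C@@H]2[C@@H](CC(=O)C(C)=C2)[C@@]1(C)Br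
F2 | step 12 | bromohydrin from 20 with bromine on C1 (concave face) and hydroxyl on C11 (convex face) | Br[C@H]1C[C@@H](OC(=O)CC(C)C)C(C)(C)[C@@H]2[C@@H](CC(=O)C(C)=C2)[C@]1(C)O
F3 | step 15 | C7 hydroxy C8 ketone from 26 (hydroxyl on the face of C5) | CC(C)=CC(=O)O[C@@H]1C[C@@H](OC(=O)CC(C)C)C(C)(C)[C@@H]2[C@H]3[C@@H](O)C(=O)[C@H](C)[C@@H]2[C@]31C
F4 | step 15 | diosphenol (C7 ketone, C8 hydroxyl, C8=C9 alkene), the enol form of the C7,C8-dione | CC(C)=CC(=O)O[C@@H]1C[C@@H](OC(=O)CC(C)C)C(C)(C)[C@@H]2[C@H]3C(=O)C(O)=C(C)[C@@H]2[C@]31C
F5 | step 15 | C8 triflate of diosphenol F4 | CC(C)=CC(=O)O[C@@H]1C[C@@H](OC(=O)CC(C)C)C(C)(C)[C@@H]2[C@H]3C(=O)C(OS(=O)(=O)C(F)(F)F)=C(C)[C@@H]2[C@]31C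
F6 | step 6 | ethyl ester corresponding to acid 12 | CC(C)(C)C(=O)O[C@@H]1C(C)=C[C@H](C(C)(C)C(=O)OCC)[C@H](C(C)=C)C1
A1 | alternative 1 | bridged α-diazo ketone (diazo group on C10, carbonyl C9, bicyclo[4.2.1] skeleton) | O=C1C=CC(C)(C)[C@@H]2[C@@H](CO[Si](C)(C)C(C)(C)C)[C@@]1(C)C(=[N+]=[N-])C2=O
A2 | alternative 1 | bicyclo[4.1.1]octenone with methyl ester on C10 and silyloxymethyl on C6 | O=C1C=CC(C)(C)[C@@H]2[C@@H](CO[Si](C)(C)C(C)(C)C)[C@@]1(C)[C@H]2C(=O)OC
A3 | alternative 2 | bicyclo[4.1.1]octenone with formyl on C6 and isopropenyl on C10 | O=C1C=CC(C)(C)[C@@H]2[C@@H](C=O)[C@@]1(C)[C@H]2C(C)=C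
A4 | alternative 2 | tricyclic diketone with C7 ketone and saturated C8–C9 | O=C1C=CC(C)(C)[C@@H]2[C@H]3C(=O)C[C@H](C)[C@@H]2[C@]31C
A5 | alternative 3 | cis-fused cycloheptenone with C6 tosylate (C11 drawn as one epimer, its configuration is lost on enolisation) | O=C1C=CC(C)(C)[C@@H]2[C@@H](OS(=O)(=O)c3ccc(C)cc3)CC=C(C)[C@@H]2[C@@H]1C
A6 | alternative 3 | tricyclic dienone with C8=C9 alkene and C7 methylene | O=C1C=CC(C)(C)[C@@H]2[C@H]3CC=C(C)[C@@H]2[C@]31C
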